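**Plan**
- Retrosynthesis: the two sulfate S–O bonds and the benzyl and MOM ethers are cut first. Ring B is then cut at C2'–C3' and C1'–C6' (retro furan–alkyne cycloaddition, after re-forming the C6'–O bridge), followed by the C2–alkyne bond, and ring C is taken back to 2,4,6-trihydroxyacetophenone.
- Enabling feature: ring B is a benzene with oxygens on adjacent C3' and C4' and the chromone on C1', para to O4'. A 3-alkoxyfuran carries these two oxygens in different forms: its ring oxygen becomes the free O3' phenol and its ether oxygen the protected O4'.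
- Forward: ring A is given; ring C closes by enaminone cyclisation; O3 is introduced by epoxidation and rearrangement and masked as a MOM ether; C2 is zincated, iodinated and alkynylated; ring B is built last from 3-(benzyloxy)furan.
- End game: MOM removal frees O3 beside the free O3', both are sulfated, and hydrogenolysis frees O5, O7 and O4'.
- Stereochemistry: the target has no stereocentre. The racemic bridgeheads of the cycloadduct vanish on aromatisation, so regiocontrol takes the place of stereocontrol.

Key step: step 9

Assumption: the target is drawn as the free bis(hydrogen sulfate); because aryl hydrogen sulfates hydrolyse under their own acidity, the compound is carried as its bis(triethylammonium) salt and the acid form is released only at the end by cold cation exchange.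

**Route**

Step 1
Reactants: 1 2,4,6-trihydroxyacetophenone
Product: 2 1-[2,4-bis(benzyloxy)-6-hydroxyphenyl]ethan-1-one
Conditions: BnBr (2.1 equiv), K2CO3 (2.2 equiv), DMF, 25 °C
Reagents that add atoms: benzyl bromide, BrCc1ccccc1
Why: Williamson ether synthesis in which the hydroxyl hydrogen-bonded to the ketone is the least nucleophilic, so two equivalents of benzyl bromide should alkylate the other two phenols and leave the one needed for ring C.

Step 2
Reactants: 2 1-[2,4-bis(benzyloxy)-6-hydroxyphenyl]ethan-1-one
Product: 4 5,7-bis(benzyloxy)-4H-chromen-4-one, via enaminone 3 (not isolated)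
Conditions: DMF-DMA, toluene, 90 °C; concentrate; then conc. HCl, CH2Cl2, 40 °C
Reagents that add atoms: N,N-dimethylformamide dimethyl acetal, COC(OC)N(C)C
Why: Condensation of the methyl ketone with the amide acetal gives the enaminone, and acid then drives 6-endo addition of the phenol oxygen to the β-carbon with loss of dimethylamine, the standard enaminone route to 2,3-unsubstituted chromones.

Step 3
Reactants: 4 5,7-bis(benzyloxy)-4H-chromen-4-one
Product: 6 5,7-bis(benzyloxy)-3-hydroxy-4H-chromen-4-one, via chromone 2,3-epoxide 5 (not isolated)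
Conditions: DMDO (acetone solution, 2 equiv), CH2Cl2, 0 °C to 25 °C; concentrate; then TsOH·H2O (cat.), CH2Cl2, 25 °C
Reagents that add atoms: dimethyldioxirane, CC1(C)OO1
Why: Dioxirane epoxidation of the C2=C3 bond followed by acid-catalysed opening at C2 (oxocarbenium ion stabilised by O1) and loss of the C3 proton is the established flavone-to-flavonol oxidation and is compatible with benzyl ethers.

Step 4
Reactants: 6 5,7-bis(benzyloxy)-3-hydroxy-4H-chromen-4-one
Product: 7 5,7-bis(benzyloxy)-3-(methoxymethoxy)-4H-chromen-4-one
Conditions: MOMCl (1.5 equiv), iPr2NEt (2 equiv), CH2Cl2, 0 °C to 25 °C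
Reagents that add atoms: chloromethyl methyl ether, COCCl
Why: O-alkylation of the acidic enolic 3-hydroxyl (MOM protection) masks O3 orthogonally to the benzyl ethers, prevents its later cyclisation onto the alkyne and provides a coordinating group for the next metalation.

Step 5
Reactants: 7 5,7-bis(benzyloxy)-3-(methoxymethoxy)-4H-chromen-4-one
Product: 9 5,7-bis(benzyloxy)-2-iodo-3-(methoxymethoxy)-4H-chromen-4-one, via chromon-2-ylzinc chloride 8 (not isolated)
Conditions: TMPZnCl·LiCl (1.3 equiv), THF, 25 °C; then I2 (1.5 equiv), THF, 0 °C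
Reagents that add atoms: iodine, II; TMPZnCl·LiCl, CC1(C)CCCC(C)(C)N1[Zn]Cl.[Li+].[Cl-] (its zinc and chloride stay only in 8)
Why: Directed deprotonative zincation of chromones at C2 with hindered TMP amide bases is established, C2–H is here the only pyranone C–H and is acidified by O1 and the 3-alkoxy group, and iodinolysis of the C–Zn bond then gives the iodide while the mild base spares the aryl and benzylic C–H bonds.

Step 6
Reactants: 9 5,7-bis(benzyloxy)-2-iodo-3-(methoxymethoxy)-4H-chromen-4-one and 10 ethynyltrimethylsilane
Product: 11 5,7-bis(benzyloxy)-3-(methoxymethoxy)-2-[(trimethylsilyl)ethynyl]-4H-chromen-4-one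
Conditions: PdCl2(PPh3)2 (3 mol%), CuI (5 mol%), Et3N (3 equiv), THF, 25 °C
Reagents that add atoms: none
Why: Sonogashira coupling, in which the 2-iodochromone behaves as a vinylogous acyl iodide and should add oxidatively to zerovalent palladium at room temperature, with a tertiary amine base that cannot displace the iodide.

Step 7
Reactants: 11 5,7-bis(benzyloxy)-3-(methoxymethoxy)-2-[(trimethylsilyl)ethynyl]-4H-chromen-4-one
Product: 12 5,7-bis(benzyloxy)-2-ethynyl-3-(methoxymethoxy)-4H-chromen-4-one
Conditions: TBAF (1.1 equiv), AcOH (1.2 equiv), THF, 0 °C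
Reagents that add atoms: none
Why: Fluoride-induced protodesilylation of the alkynylsilane, with acetic acid as proton source so that no alkoxide or hydroxide is present to add to the electrophilic alkyne.

Step 8
Reactants: 13 3-bromofuran and 14 benzyl alcohol
Product: 15 3-(benzyloxy)furan
Conditions: CuI (10 mol%), 3,4,7,8-tetramethyl-1,10-phenanthroline (20 mol%), Cs2CO3 (1.5 equiv), 14 (2 equiv), toluene, 100 °C, sealed tube
Reagents that add atoms: none
Why: Ullmann-type copper-catalysed C–O coupling of a heteroaryl bromide with a primary alcohol, the phenanthroline ligand allowing the bromide to react below the temperature at which the furan is lost.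

Step 9
Reactants: 12 5,7-bis(benzyloxy)-2-ethynyl-3-(methoxymethoxy)-4H-chromen-4-one and 15 3-(benzyloxy)furan
Product: 17 5,7-bis(benzyloxy)-2-[4-(benzyloxy)-3-hydroxyphenyl]-3-(methoxymethoxy)-4H-chromen-4-one, via 7-oxanorbornadiene cycloadduct 16 (not isolated)
Conditions: 15 (3 equiv), toluene (1 M), 80 °C, sealed tube; then CSA (0.2 equiv), 4 Å MS, CH2Cl2, 0 °C
Reagents that add atoms: none
Why: Proposed new method: a 2-ethynylchromone has not been used as a furan dienophile, but its alkyne is the terminus of a vinylogous ynone (C4=O, C3=C2, C≡C) and should undergo a normal-demand, asynchronous [4+2] cycloaddition with the electron-rich 3-alkoxyfuran, the closest known reaction type being the Diels–Alder reaction of furans with ynones or propiolates followed by acid isomerisation of the 7-oxanorbornadiene to a phenol. Ring B closes by intermolecular [4+2] cycloaddition, furan C2 (largest HOMO coefficient, β-carbon of the enol ether) bonding to the terminal alkyne carbon (C2'–C3') and furan C5 to the internal carbon (C1'–C6'), which is the para orientation of a 2-alkoxydiene and places the chromone opposite the benzyloxy carbon. Anhydrous acid then ionises the bridge C–O bond at C6', the only bridgehead whose cation is a vinylogous oxocarbenium ion stabilised by the 4'-benzyloxy group, and loss of the C3' proton from the resulting hydroxycyclohexadienyl cation aromatises the ring with the oxygen retained on C3'. The two bridgehead stereocentres of 16 form as a racemate, need no control and vanish on aromatisation. The selectivities required are the regiochemistry of the cycloaddition and the direction of bridge opening, both dictated by the 3-benzyloxy group of the furan; water is excluded so that the enol ether is not hydrolysed to a ketone that would end as the undifferentiated catechol, and catalytic sulfonic acid at 0 °C should leave the MOM acetal in place.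

Step 10
Reactants: 17 5,7-bis(benzyloxy)-2-[4-(benzyloxy)-3-hydroxyphenyl]-3-(methoxymethoxy)-4H-chromen-4-one
Product: 18 5,7-bis(benzyloxy)-2-[4-(benzyloxy)-3-hydroxyphenyl]-3-hydroxy-4H-chromen-4-one
Conditions: HCl (1.25 M in MeOH), THF, 40 °C
Reagents that add atoms: none
Why: Acid-catalysed acetal exchange with methanol (MOM cleavage) should free the 3-hydroxyl while the benzyl ethers and the flavone core are inert.

Step 11
Reactants: 18 5,7-bis(benzyloxy)-2-[4-(benzyloxy)-3-hydroxyphenyl]-3-hydroxy-4H-chromen-4-one
Product: 19 bis(triethylammonium) 5,7-bis(benzyloxy)-2-[4-(benzyloxy)-3-(sulfonatooxy)phenyl]-4-oxo-4H-chromen-3-yl sulfate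
Conditions: SO3·NEt3 (8 equiv), Et3N (2 equiv), DMF, 50 °C; size-exclusion chromatography (MeOH)
Reagents that add atoms: sulfur trioxide–triethylamine complex, CC[N+](CC)(CC)S(=O)(=O)[O-]
Why: O-sulfation with a sulfur trioxide–amine complex, as used for partially benzylated flavonols, should convert the only two free hydroxyls (enolic O3 and phenolic O3') into sulfate monoester salts.

Step 12
Reactants: 19 bis(triethylammonium) 5,7-bis(benzyloxy)-2-[4-(benzyloxy)-3-(sulfonatooxy)phenyl]-4-oxo-4H-chromen-3-yl sulfate
Product: 21 quercetin 3,3'-bis(hydrogen sulfate) (the target), via bis(triethylammonium) quercetin 3,3'-bissulfate 20 (not isolated)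
Conditions: H2 (1 atm), Pd/C (10 wt%), MeOH/THF, 25 °C; filter; then sulfonic acid cation-exchange resin (H+ form), MeOH/H2O, 0 °C; freeze-dry
Reagents that add atoms: none
Why: Hydrogenolysis of the three benzyl ethers over palladium on carbon, which aryl sulfate monoester salts and the flavonol double bond tolerate, followed by proton-for-ammonium ion exchange, should deliver the acid form.

**Compound list**

1 | 2,4,6-trihydroxyacetophenone | CC(=O)c1c(O)cc(O)cc1O | starting material
2 | 1-[2,4-bis(benzyloxy)-6-hydroxyphenyl]ethan-1-one | CC(=O)c1c(O)cc(OCc2ccccc2)cc1OCc1ccccc1 | intermediate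
3 | (E)-1-[2,4-bis(benzyloxy)-6-hydroxyphenyl]-3-(dimethylamino)prop-2-en-1-one (enaminone) | CN(C)/C=C/C(=O)c1c(O)cc(OCc2ccccc2)cc1OCc1ccccc1 | intermediate (not isolated)
4 | 5,7-bis(benzyloxy)-4H-chromen-4-one | O=c1ccoc2cc(OCc3ccccc3)cc(OCc3ccccc3)c12 | intermediate
5 | 5,7-bis(benzyloxy)-2,3-epoxychroman-4-one (cis-fused, racemate, one enantiomer drawn) | O=C1[C@H]2O[C@H]2Oc2cc(OCc3ccccc3)cc(OCc3ccccc3)c21 | intermediate (not isolated)
6 | 5,7-bis(benzyloxy)-3-hydroxy-4H-chromen-4-one | O=c1c(O)coc2cc(OCc3ccccc3)cc(OCc3ccccc3)c12 | intermediate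
7 | 5,7-bis(benzyloxy)-3-(methoxymethoxy)-4H-chromen-4-one | COCOc1coc2cc(OCc3ccccc3)cc(OCc3ccccc3)c2c1=O | intermediate
8 | [5,7-bis(benzyloxy)-3-(methoxymethoxy)-4-oxo-4H-chromen-2-yl]zinc chloride (LiCl complex) | COCOc1c([Zn]Cl)oc2cc(OCc3ccccc3)cc(OCc3ccccc3)c2c1=O | intermediate (not isolated)
9 | 5,7-bis(benzyloxy)-2-iodo-3-(methoxymethoxy)-4H-chromen-4-one | COCOc1c(I)oc2cc(OCc3ccccc3)cc(OCc3ccccc3)c2c1=O | intermediate
10 | ethynyltrimethylsilane | C[Si](C)(C)C#C | starting material
11 | 5,7-bis(benzyloxy)-3-(methoxymethoxy)-2-[(trimethylsilyl)ethynyl]-4H-chromen-4-one | COCOc1c(C#C[Si](C)(C)C)oc2cc(OCc3ccccc3)cc(OCc3ccccc3)c2c1=O | intermediate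
12 | 5,7-bis(benzyloxy)-2-ethynyl-3-(methoxymethoxy)-4H-chromen-4-one | C#Cc1oc2cc(OCc3ccccc3)cc(OCc3ccccc3)c2c(=O)c1OCOC | intermediate (key-step precursor)
13 | 3-bromofuran | Brc1ccoc1 | starting material
14 | benzyl alcohol | OCc1ccccc1 | starting material
15 | 3-(benzyloxy)furan | c1cc(OCc2ccccc2)co1 | intermediate (key-step precursor)
16 | 5,7-bis(benzyloxy)-2-[5-(benzyloxy)-7-oxabicyclo[2.2.1]hepta-2,5-dien-2-yl]-3-(methoxymethoxy)-4H-chromen-4-one (racemate, one enantiomer drawn) | [C@@H]12C(c3oc4cc(OCc5ccccc5)cc(OCc5ccccc5)c4c(=O)c3OCOC)=C[C@@H](O1)C(OCc1ccccc1)=C2 | intermediate (not isolated)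
17 | 5,7-bis(benzyloxy)-2-[4-(benzyloxy)-3-hydroxyphenyl]-3-(methoxymethoxy)-4H-chromen-4-one | O=c1c(OCOC)c(-c2ccc(OCc3ccccc3)c(O)c2)oc2cc(OCc3ccccc3)cc(OCc3ccccc3)c12 | intermediate (key-step product)
18 | 5,7-bis(benzyloxy)-2-[4-(benzyloxy)-3-hydroxyphenyl]-3-hydroxy-4H-chromen-4-one | O=c1c(O)c(-c2ccc(OCc3ccccc3)c(O)c2)oc2cc(OCc3ccccc3)cc(OCc3ccccc3)c12 | intermediate
19 | bis(triethylammonium) 5,7-bis(benzyloxy)-2-[4-(benzyloxy)-3-(sulfonatooxy)phenyl]-4-oxo-4H-chromen-3-yl sulfate | O=c1c(OS(=O)(=O)[O-])c(-c2ccc(OCc3ccccc3)c(OS(=O)(=O)[O-])c2)oc2cc(OCc3ccccc3)cc(OCc3ccccc3)c12.CC[NH+](CC)CC.CC[NH+](CC)CC | intermediate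
20 | bis(triethylammonium) quercetin 3,3'-bissulfate | O=c1c(OS(=O)(=O)[O-])c(-c2ccc(O)c(OS(=O)(=O)[O-])c2)oc2cc(O)cc(O)c12.CC[NH+](CC)CC.CC[NH+](CC)CC | intermediate (not isolated)
21 | quercetin 3,3'-bis(hydrogen sulfate) | O=c1c(OS(=O)(=O)O)c(-c2ccc(O)c(OS(=O)(=O)O)c2)oc2cc(O)cc(O)c12 | target

**Step count**

Total: 12 steps. Longest linear sequence: 11 steps (1 to 21 through steps 1–7 and 9–12); step 8 supplies the furan.

**Steps most likely to fail**

1. Step 9 (proposed new method). The cycloaddition may be too slow for an alkyne that is activated only through the electron-rich pyranone. Cycloreversion, thermal decay of the furan or Michael-type C-alkenylation of the furan without ring closure could then take over. In the acid stage, hydrolysis of the enol ether could compete with bridge opening and erase the O3'/O4' distinction.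
Fallback (known chemistry), from iodide 9 back to phenol 17: Suzuki–Miyaura coupling of 9 with commercially listed [4-(benzyloxy)-3-formylphenyl]boronic acid (Pd(PPh3)4, K3PO4, dioxane, 80 °C) should give 2-(benzyloxy)-5-[5,7-bis(benzyloxy)-3-(methoxymethoxy)-4-oxo-4H-chromen-2-yl]benzaldehyde F1. Baeyer–Villiger (Dakin-type) oxidation with mCPBA and NaHCO3 in CH2Cl2, where the ortho-benzyloxy group favours aryl migration, should give 2-(benzyloxy)-5-[5,7-bis(benzyloxy)-3-(methoxymethoxy)-4-oxo-4H-chromen-2-yl]phenyl formate F2. Methanolysis (K2CO3, MeOH, 0 °C) then frees the 3'-phenol and rejoins the route at 17. Here the ring B oxygens are told apart by the aldehyde instead of by the furan.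

2. Step 8. Oxidative addition of the volatile, electron-rich 3-bromofuran to copper may be sluggish, and the acid- and air-sensitive enol-ether furan may be lost by evaporation or decomposition during isolation.
Fallback, from benzyl alcohol 14 back to furan 15: commercial 4,4-diethoxybut-2-yn-1-ol is cyclised with Ph3PAuNTf2 (2 mol%) in CH2Cl2 containing 14 (5 equiv) at 25 °C. This is the known gold-catalysed route to 3-alkoxyfurans from acetal-bearing propargylic alcohols, in which the added alcohol becomes the 3-alkoxy group and ethanol is lost. It should give 15 directly under neutral, room-temperature conditions; no compound outside the list is formed (F0).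

3. Step 11. Sulfation of the hindered, hydrogen-bonded enolic 3-hydroxyl may stall at the 3'-monosulfate, and sulfate may be lost during purification of the polar bis-salt.
Fallback, from diol 18 back to target 21: 18 is treated with 2,2,2-trichloroethyl chlorosulfate, Et3N and DMAP in THF at 0 °C to give the neutral, chromatographable diester 5,7,4'-tri-O-benzylquercetin 3,3'-bis(2,2,2-trichloroethyl sulfate) F3. Pd/C with HCO2NH4 in MeOH at 25 °C should then remove both trichloroethyl groups (reductive β-elimination) and the three benzyl ethers to give diammonium quercetin 3,3'-bissulfate F4. The same cold cation exchange as in step 12 gives 21.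

**Further compounds**

F1 | step 9 | 2-(benzyloxy)-5-[5,7-bis(benzyloxy)-3-(methoxymethoxy)-4-oxo-4H-chromen-2-yl]benzaldehyde | O=Cc1cc(-c2oc3cc(OCc4ccccc4)cc(OCc4ccccc4)c3c(=O)c2OCOC)ccc1OCc1ccccc1
F2 | step 9 | 2-(benzyloxy)-5-[5,7-bis(benzyloxy)-3-(methoxymethoxy)-4-oxo-4H-chromen-2-yl]phenyl formate | O=COc1cc(-c2oc3cc(OCc4ccccc4)cc(OCc4ccccc4)c3c(=O)c2OCOC)ccc1OCc1ccccc1
F0 | step 8 | none | none
F3 | step 11 | 5,7,4'-tri-O-benzylquercetin 3,3'-bis(2,2,2-trichloroethyl sulfate) | O=c1c(OS(=O)(=O)OCC(Cl)(Cl)Cl)c(-c2ccc(OCc3ccccc3)c(OS(=O)(=O)OCC(Cl)(Cl)Cl)c2)oc2cc(OCc3ccccc3)cc(OCc3ccccc3)c12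
F4 | step 11 | diammonium quercetin 3,3'-bissulfate | O=c1c(OS(=O)(=O)[O-])c(-c2ccc(O)c(OS(=O)(=O)[O-])c2)oc2cc(O)cc(O)c12.[NH4+].[NH4+]
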